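Numbering: ring C1 = tertiary carbinol, C2 = CH2, C3 = secondary carbinol, C4=C5 = alkene, C6 = CH2. The side chain is C1′–C16′, with the Z-alkene at C12′=C13′ and phenyl on C16′.
Cuts, in retrosynthetic order: C12′=C13′ (Wittig); the C3–O bond (Pd-catalysed allylic substitution on a carbonate bridging the C1 and C3 oxygens); the bridge itself (C3–O from iodocarbonation, C4=C5 from loss of HI); C1–C1′ (Grignard addition to cyclohex-3-enone).
Forward: the carbocycle is bought as the Birch diene of anisole and the C12 chain is joined at C1. The six-membered carbonate ring then closes onto C3 to give a 2,4-dioxabicyclo[3.3.1]nonane, the key step opens it again, and the 4-phenylbutylidene end is joined last.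
Enabling feature: C1 is a stereocentre only because its ring arms C2 and C6 run to unlike ends of the C3–C4–C5 unit (C3 oxygenated, C5 not). Once C3–O is ionised, the η3-cyclohexenyl unit has a mirror plane through C1 and C4, so a racemic precursor converges on one meso intermediate.
Stereochemistry: the chiral diphosphine on Pd picks one enantiotopic allyl terminus and so sets C1 and C3 (both S) together. The cis-1,3 relation comes from the bridge plus double inversion, and the Z-alkene from a non-stabilised ylide free of lithium salts.

Key step: step 7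

Assumption: the (R,R)-DACH-phenyl ligand is taken to give the (S)-configured allylic ester, as on the parent cyclohex-2-enyl system; sense and ee are to be checked on the product of step 7 (chiral HPLC, MTPA ester of the derived alcohol), and the (S,S)-ligand is used if the sense is reversed.
Abbreviations: TBDPS = tert-butyldiphenylsilyl; Piv = pivaloyl; (R,R)-DACH-phenyl ligand = (1R,2R)-N,N′-bis[2-(diphenylphosphino)benzoyl]cyclohexane-1,2-diamine.

Step 1
Reactants: 1 12-bromododecan-1-ol
Product: 2 (12-bromododecyloxy)(tert-butyl)diphenylsilane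
Conditions: TBDPSCl (1.1 equiv), imidazole (2.0 equiv), CH2Cl2, 0 °C → rt
Reagents that add atoms: tert-butyl(chloro)diphenylsilane (TBDPSCl), CC(C)(C)[Si](Cl)(c1ccccc1)c1ccccc1
Why: Imidazole-promoted silyl ether formation on a primary alcohol gives a TBDPS ether that should survive Grignard formation, n-BuLi, IBr, DBU and the Pd step, and CH2Cl2 is chosen over DMF so that chloride or imidazole does not displace the primary bromide.

Step 2
Reactants: 3 1-methoxycyclohexa-1,4-diene
Product: 4 cyclohex-3-en-1-one
Conditions: oxalic acid dihydrate (10 mol %), THF–H2O, rt, about 1 h; extract into Et2O, dry (MgSO4, then 4 Å MS), use at once as a solution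
Reagents that add atoms: water, O
Why: Acid-catalysed enol ether hydrolysis with a weak acid at room temperature protonates the enol ether carbon and releases the ketone, yet is too mild to pull the isolated C=C into conjugation if the product is used immediately.

Step 3
Reactants: 2 (12-bromododecyloxy)(tert-butyl)diphenylsilane; 4 cyclohex-3-en-1-one
Product: 6 racemic 1-[12-(tert-butyldiphenylsilyloxy)dodecyl]cyclohex-3-en-1-ol, via Grignard reagent 5 (not isolated)
Conditions: (i) 2, Mg turnings (I2-activated), THF, 45 °C; (ii) 4 (1.3 equiv) and LaCl3·2LiCl (1.0 equiv), THF, 0 °C briefly, then −78 °C, add 5, → −20 °C; aq NH4Cl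
Reagents that add atoms: magnesium, [Mg] (retained only in intermediate 5)
Why: This is a Grignard 1,2-addition to a ketone in which the oxophilic lanthanide salt activates the carbonyl and tempers the basicity of the reagent, holding back enolisation and conjugation of the β,γ-enone; C1 is formed racemic, which does not matter because step 7 erases and resets it.

Step 4
Reactants: 6 racemic 1-[12-(tert-butyldiphenylsilyloxy)dodecyl]cyclohex-3-en-1-ol
Product: 8 racemic tert-butyl 1-[12-(tert-butyldiphenylsilyloxy)dodecyl]cyclohex-3-en-1-yl carbonate, via lithium alkoxide 7 (not isolated)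
Conditions: n-BuLi (1.05 equiv), THF, −78 → 0 °C; Boc2O (1.3 equiv), 0 °C → rt
Reagents that add atoms: di-tert-butyl dicarbonate (Boc2O), CC(C)(C)OC(=O)OC(=O)OC(C)(C)C; n-butyllithium, [Li]CCCC (lithium retained only in intermediate 7)
Why: O-acylation of a preformed tertiary lithium alkoxide with Boc2O forms the mixed carbonate, prior deprotonation being needed because the hindered neutral alcohol acylates only sluggishly.

Step 5
Reactants: 8 racemic tert-butyl 1-[12-(tert-butyldiphenylsilyloxy)dodecyl]cyclohex-3-en-1-yl carbonate
Product: 9 racemic (1RS,5RS,6RS)-6-iodo-1-[12-(tert-butyldiphenylsilyloxy)dodecyl]-2,4-dioxabicyclo[3.3.1]nonan-3-one (carbonate bridging the C1 and C3 oxygens, iodine on C4 trans to the C3 oxygen)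
Conditions: IBr (1.3 equiv), PhMe, −80 °C; aq Na2S2O3/NaHCO3
Reagents that add atoms: iodine monobromide, BrI
Why: In this iodocarbonation (electrophilic cyclofunctionalisation of a homoallylic tert-butyl carbonate) the carbonyl oxygen of the axial carbonate opens the iodonium ion at C3 from the opposite face in a 6-exo, trans-diaxial manner and tert-butyl is lost, so O–C3 ends cis to O–C1 and iodine at C4 trans to it, while attack at C4 would require a seven-membered [3.2.2] bridge.

Step 6
Reactants: 9 racemic bridged iodo carbonate
Product: 10 racemic (1RS,5RS)-1-[12-(tert-butyldiphenylsilyloxy)dodecyl]-2,4-dioxabicyclo[3.3.1]non-6-en-3-one (bridged allylic carbonate, alkene C4=C5)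
Conditions: DBU (2.5 equiv), PhMe, 80 °C
Reagents that add atoms: none
Why: This is an E2 dehydroiodination with DBU, as in the classical iodolactone-to-unsaturated-lactone sequence, and because the axial iodide on C4 has an antiperiplanar hydrogen only on C5 (H–C3 is equatorial) the alkene can form only as C4=C5, which leaves the C3–O bond allylic.

Step 7
Reactants: 10 racemic bridged allylic carbonate
Product: 11 (1S,5S)-5-hydroxy-5-[12-(tert-butyldiphenylsilyloxy)dodecyl]cyclohex-2-en-1-yl pivalate
Conditions: Pd2(dba)3·CHCl3 (2.5 mol %), (R,R)-DACH-phenyl ligand (7.5 mol %), PivOH (1.5 equiv), degassed CH2Cl2, 0 °C → rt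
Reagents that add atoms: pivalic acid, CC(C)(C)C(=O)O
Why: Proposed new method: Pd(0) binds the C4=C5 alkene of 10 on the face away from the bridge and expels the pseudoaxial allylic C3–O bond, so that each enantiomer of 10 ends in the same η3-allyl complex over C3–C4–C5, which has a mirror plane through C1 and C4 and carries Pd trans to the C1 oxygen. The pendant C1 carbonate anion can either snap back onto C3 or C5, which only interconverts the enantiomers of 10, or take a proton from PivOH and lose CO2, which frees the tertiary hydroxyl and one pivalate ion. That pivalate attacks from outside, anti to Pd, at the allyl terminus left open by the chiral pocket of the ligand and forms the new C3–O bond; no ring is closed and the six-membered carbonate ring is opened. The closest known reaction types are the Tsuji–Trost deracemisation of racemic cycloalk-2-enyl carbonates with carboxylate nucleophiles through a meso π-allyl and the Pd(0) opening of bridged allylic lactones and of vinyl-substituted cyclic carbonates, whereas a bridged cyclic carbonate as leaving group on a 5,5-disubstituted cyclohexenyl ring has not been shown. C3 and C1 become stereocentres in the same bond formation: their cis relation is fixed by double inversion (Pd anti to the bridge oxygen, pivalate anti to Pd) and their absolute configuration by the ligand, since attack at the other terminus would give the mirror image. The only selectivity required is thus the choice between enantiotopic termini, because the symmetry of the allyl unit removes any regiochemical issue, the bridge of 10 fixes the face of ionisation, and the slowly ionising pivalate shields 11 from erosion.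

Step 8
Reactants: 11 (1S,5S)-5-hydroxy-5-[12-(tert-butyldiphenylsilyloxy)dodecyl]cyclohex-2-en-1-yl pivalate
Product: 12 (1S,5S)-5-hydroxy-5-(12-hydroxydodecyl)cyclohex-2-en-1-yl pivalate
Conditions: TBAF (1.5 equiv), AcOH (1.5 equiv), THF, rt
Reagents that add atoms: none
Why: This is a fluoride-mediated silyl ether cleavage, buffered with AcOH so that the medium stays non-basic and the pivalate neither migrates to the cis tertiary hydroxyl nor is hydrolysed.

Step 9
Reactants: 12 (1S,5S)-5-hydroxy-5-(12-hydroxydodecyl)cyclohex-2-en-1-yl pivalate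
Product: 13 (1S,5S)-5-hydroxy-5-(12-oxododecyl)cyclohex-2-en-1-yl pivalate
Conditions: TPAP (5 mol %), NMO (1.5 equiv), 4 Å MS, CH2Cl2, rt
Reagents that add atoms: none
Why: The Ley–Griffith oxidation takes the primary alcohol to the aldehyde under neutral, anhydrous conditions that leave the non-oxidisable tertiary alcohol, the allylic ester and the acid-sensitive ring untouched.

Step 10
Reactants: 14 (4-bromobutyl)benzene
Product: 15 (4-phenylbutyl)triphenylphosphonium bromide
Conditions: PPh3 (1.05 equiv), MeCN, reflux; precipitate with Et2O, dry under vacuum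
Reagents that add atoms: triphenylphosphine, c1ccccc1P(c1ccccc1)c1ccccc1
Why: SN2 quaternisation of triphenylphosphine by an unhindered primary bromide gives a crystalline salt that can be dried rigorously for the olefination.

Step 11
Reactants: 13 (1S,5S)-5-hydroxy-5-(12-oxododecyl)cyclohex-2-en-1-yl pivalate; 15 (4-phenylbutyl)triphenylphosphonium bromide
Product: 17 (1S,5S)-5-hydroxy-5-[(12Z)-16-phenylhexadec-12-en-1-yl]cyclohex-2-en-1-yl pivalate, via phosphonium ylide 16 (not isolated)
Conditions: 15 (1.8 equiv), NaHMDS (1.7 equiv), THF, 0 °C; then −78 °C, add 13, → 0 °C; pH 7 buffer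
Reagents that add atoms: none
Why: In this Wittig olefination a non-stabilised ylide under lithium-salt-free conditions forms the cis-oxaphosphetane under kinetic control at low temperature and so should give the Z-alkene, while the salt is kept in slight excess over the base so that no amide remains, the tertiary alcohol is far too weak an acid to quench the ylide, and the hindered pivalate is not attacked in the cold.

Step 12
Reactants: 17 (1S,5S)-5-hydroxy-5-[(12Z)-16-phenylhexadec-12-en-1-yl]cyclohex-2-en-1-yl pivalate
Product: 18 (1S,3S)-1-[(12Z)-16-phenylhexadec-12-en-1-yl]cyclohex-4-ene-1,3-diol (CNP0333899.1)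
Conditions: DIBAL-H (3.5 equiv), CH2Cl2, −78 °C; aq Rochelle salt; chromatography on Et3N-deactivated silica
Reagents that add atoms: none
Why: Reductive ester cleavage with DIBAL-H removes the hindered pivalate at low temperature without acid or strong base, so the dehydration-prone tertiary/allylic diol, both alkenes and both stereocentres stay as they are.

Compound list
1 | 12-bromododecan-1-ol | OCCCCCCCCCCCCBr | starting material
2 | (12-bromododecyloxy)(tert-butyl)diphenylsilane | BrCCCCCCCCCCCCO[Si](c1ccccc1)(c1ccccc1)C(C)(C)C | intermediate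
3 | 1-methoxycyclohexa-1,4-diene | COC1=CCC=CC1 | starting material
4 | cyclohex-3-en-1-one | O=C1CC=CCC1 | intermediate
5 | [12-(tert-butyldiphenylsilyloxy)dodecyl]magnesium bromide (not isolated) | Br[Mg]CCCCCCCCCCCCO[Si](c1ccccc1)(c1ccccc1)C(C)(C)C | intermediate
6 | racemic 1-[12-(tert-butyldiphenylsilyloxy)dodecyl]cyclohex-3-en-1-ol | OC1(CCCCCCCCCCCCO[Si](c2ccccc2)(c2ccccc2)C(C)(C)C)CC=CCC1 | intermediate
7 | lithium alkoxide of 6 (racemic, not isolated) | [Li+].[O-]C1(CCCCCCCCCCCCO[Si](c2ccccc2)(c2ccccc2)C(C)(C)C)CC=CCC1 | intermediate
8 | racemic tert-butyl 1-[12-(tert-butyldiphenylsilyloxy)dodecyl]cyclohex-3-en-1-yl carbonate | CC(C)(C)OC(=O)OC1(CCCCCCCCCCCCO[Si](c2ccccc2)(c2ccccc2)C(C)(C)C)CC=CCC1 | intermediate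
9 | racemic (1RS,5RS,6RS)-6-iodo-1-[12-(tert-butyldiphenylsilyloxy)dodecyl]-2,4-dioxabicyclo[3.3.1]nonan-3-one (one enantiomer drawn) | O=C1O[C@@H]2[C@@H](I)CC[C@](CCCCCCCCCCCCO[Si](c3ccccc3)(c3ccccc3)C(C)(C)C)(O1)C2 | intermediate
10 | racemic (1RS,5RS)-1-[12-(tert-butyldiphenylsilyloxy)dodecyl]-2,4-dioxabicyclo[3.3.1]non-6-en-3-one (one enantiomer drawn) | O=C1O[C@@H]2C=CC[C@](CCCCCCCCCCCCO[Si](c3ccccc3)(c3ccccc3)C(C)(C)C)(O1)C2 | intermediate
11 | (1S,5S)-5-hydroxy-5-[12-(tert-butyldiphenylsilyloxy)dodecyl]cyclohex-2-en-1-yl pivalate | CC(C)(C)C(=O)O[C@@H]1C=CC[C@@](O)(CCCCCCCCCCCCO[Si](c2ccccc2)(c2ccccc2)C(C)(C)C)C1 | intermediate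
12 | (1S,5S)-5-hydroxy-5-(12-hydroxydodecyl)cyclohex-2-en-1-yl pivalate | CC(C)(C)C(=O)O[C@@H]1C=CC[C@@](O)(CCCCCCCCCCCCO)C1 | intermediate
13 | (1S,5S)-5-hydroxy-5-(12-oxododecyl)cyclohex-2-en-1-yl pivalate | CC(C)(C)C(=O)O[C@@H]1C=CC[C@@](O)(CCCCCCCCCCCC=O)C1 | intermediate
14 | (4-bromobutyl)benzene | BrCCCCc1ccccc1 | starting material
15 | (4-phenylbutyl)triphenylphosphonium bromide | [Br-].c1ccccc1CCCC[P+](c1ccccc1)(c1ccccc1)c1ccccc1 | intermediate
16 | (4-phenylbutylidene)triphenylphosphorane (not isolated) | c1ccccc1CCCC=P(c1ccccc1)(c1ccccc1)c1ccccc1 | intermediate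
17 | (1S,5S)-5-hydroxy-5-[(12Z)-16-phenylhexadec-12-en-1-yl]cyclohex-2-en-1-yl pivalate | CC(C)(C)C(=O)O[C@@H]1C=CC[C@@](O)(CCCCCCCCCCC/C=C\CCCc2ccccc2)C1 | intermediate
18 | (1S,3S)-1-[(12Z)-16-phenylhexadec-12-en-1-yl]cyclohex-4-ene-1,3-diol | O[C@@H]1C=CC[C@@](O)(CCCCCCCCCCC/C=C\CCCc2ccccc2)C1 | target

Total step count: 12.
Longest linear sequence: 10 steps (1 → 2 → 6 → 8 → 9 → 10 → 11 → 12 → 13 → 17 → 18; the same length when counted from 3).

Steps most likely to fail

Step 7 (new method).
- **What may go wrong:** The ligand may discriminate poorly between the two enantiotopic allyl termini, because the C1 chain lies on the Pd face of the ring. Return of the tethered carbonate may outrun decarboxylation, so that the substrate only racemises. β-Hydride loss from the allyl complex, followed by dehydration, would lead towards aromatisation.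
- **Fallback:** This uses known chemistry and replaces asymmetric catalysis by resolution. It sets out from 10, and methanolysis of the carbonate (K2CO3, MeOH, rt) gives racemic cis-1-[12-(tert-butyldiphenylsilyloxy)dodecyl]cyclohex-4-ene-1,3-diol F1. Lipase-catalysed acylative kinetic resolution (Pseudomonas cepacia lipase or Candida antarctica lipase B, vinyl acetate, MTBE, rt, stopped near half conversion) touches only the secondary allylic hydroxyl. With the C2 arm and its quaternary carbon as the large group, it should give (1S,5S)-5-hydroxy-5-[12-(tert-butyldiphenylsilyloxy)dodecyl]cyclohex-2-en-1-yl acetate F2, which is separated from the unreacted antipodal diol by chromatography. Methanolysis (K2CO3, MeOH) gives (1S,3S)-1-[12-(tert-butyldiphenylsilyloxy)dodecyl]cyclohex-4-ene-1,3-diol F3. If the enzyme prefers the other enantiomer, this same diol is simply the recovered alcohol. PivCl, pyridine and catalytic DMAP at 0 °C acylate the secondary hydroxyl alone, and the route is rejoined at 11. The price is the loss of half the material.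

Step 3.
- **What may go wrong:** The Grignard reagent may enolise the β,γ-unsaturated ketone, the double bond may drift into conjugation before or during the addition, and Wurtz coupling may occur while the reagent is made.
- **Fallback:** The ring is built by metathesis instead of being bought as the ketone. The fallback sets out from 2, whose Grignard reagent 5 is acylated with N-methoxy-N-methylpent-4-enamide (Weinreb ketone synthesis, THF, 0 °C) to give 17-(tert-butyldiphenylsilyloxy)heptadec-1-en-5-one F4. Allylmagnesium bromide (THF, −78 °C) adds to give racemic 5-allyl-17-(tert-butyldiphenylsilyloxy)heptadec-1-en-5-ol F5. Ring-closing metathesis of its allyl and but-3-enyl arms (second-generation Grubbs catalyst, CH2Cl2, 40 °C) closes the cyclohexene, and the route is rejoined at 6.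

Step 6.
- **What may go wrong:** DBU or adventitious water may attack the strained carbonate carbonyl, and the released C3 alkoxide could then close an epoxide, in competition with a slow E2 reaction.
- **Fallback:** Base-induced anti elimination is replaced by a neutral syn elimination, and steps 5 and 6 are replaced together. The fallback sets out from 8. Phenylselenocarbonation (PhSeCl, CH2Cl2, −78 °C) follows the same anti, 6-exo course as the iodine reaction and gives racemic (1RS,5RS,6RS)-6-(phenylselanyl)-1-[12-(tert-butyldiphenylsilyloxy)dodecyl]-2,4-dioxabicyclo[3.3.1]nonan-3-one F6. Oxidation (30 % H2O2, pyridine, CH2Cl2, 0 °C) gives the corresponding selenoxide F7. At or below room temperature this undergoes selenoxide syn elimination away from the oxygen-bearing C3, as such eliminations normally do. The alkene forms at C4=C5, and the route is rejoined at 10.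

Further compounds
F1 | step 7 | racemic cis-1-[12-(tert-butyldiphenylsilyloxy)dodecyl]cyclohex-4-ene-1,3-diol (both enantiomers written) | O[C@@H]1C=CC[C@@](O)(CCCCCCCCCCCCO[Si](c2ccccc2)(c2ccccc2)C(C)(C)C)C1.O[C@H]1C=CC[C@](O)(CCCCCCCCCCCCO[Si](c2ccccc2)(c2ccccc2)C(C)(C)C)C1
F2 | step 7 | (1S,5S)-5-hydroxy-5-[12-(tert-butyldiphenylsilyloxy)dodecyl]cyclohex-2-en-1-yl acetate | CC(=O)O[C@@H]1C=CC[C@@](O)(CCCCCCCCCCCCO[Si](c2ccccc2)(c2ccccc2)C(C)(C)C)C1
F3 | step 7 | (1S,3S)-1-[12-(tert-butyldiphenylsilyloxy)dodecyl]cyclohex-4-ene-1,3-diol | O[C@@H]1C=CC[C@@](O)(CCCCCCCCCCCCO[Si](c2ccccc2)(c2ccccc2)C(C)(C)C)C1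
F4 | step 3 | 17-(tert-butyldiphenylsilyloxy)heptadec-1-en-5-one | C=CCCC(=O)CCCCCCCCCCCCO[Si](c1ccccc1)(c1ccccc1)C(C)(C)C
F5 | step 3 | racemic 5-allyl-17-(tert-butyldiphenylsilyloxy)heptadec-1-en-5-ol | C=CCCC(O)(CC=C)CCCCCCCCCCCCO[Si](c1ccccc1)(c1ccccc1)C(C)(C)C
F6 | step 6 | racemic (1RS,5RS,6RS)-6-(phenylselanyl)-1-[12-(tert-butyldiphenylsilyloxy)dodecyl]-2,4-dioxabicyclo[3.3.1]nonan-3-one (one enantiomer drawn) | O=C1O[C@@H]2[C@@H]([Se]c3ccccc3)CC[C@](CCCCCCCCCCCCO[Si](c3ccccc3)(c3ccccc3)C(C)(C)C)(O1)C2
F7 | step 6 | selenoxide of F6, 6-(benzeneseleninyl) analogue (mixture at selenium, not isolated) | O=C1O[C@@H]2[C@@H]([Se](=O)c3ccccc3)CC[C@](CCCCCCCCCCCCO[Si](c3ccccc3)(c3ccccc3)C(C)(C)C)(O1)C2
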